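**Retrosynthetic overview**

1. The target is read as catechin-(4α→8)-gallocatechin-(4β→8)-catechin. The upper interflavan bond is 3,4-trans; the lower one, from C4 of ring C of the gallocatechin unit to C8 of ring A of the terminal catechin, is 3,4-cis, the sense that untethered cationic coupling of a 2,3-trans unit does not favour.
2. Key disconnection: that C4–C8 bond, made by a strap-directed, thiophile-triggered macrocyclising Friedel–Crafts alkylation of a seco-trimer in which a glutarate diester joins O3 of the gallocatechin unit to O3 of the terminal catechin. The strap and one acetate are then removed and thirteen benzyl ethers hydrogenolysed.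
3. Enabling feature: in ring C of the middle unit O3 is β, next to C4 and cis to the bond to be made; C4 is benzylic to ring A, whose O1, O5 and O7 stabilise a C4 cation; the terminal catechin has its own O3 five bonds from C8 of its ring A, so a five-carbon diacid spans the two oxygens and holds C8 over the β face of C4.
4. Earlier disconnection: C4 (upper catechin)–C8 (gallocatechin), intermolecular, with 3-acetoxy participation for 4α. Orthogonal leaving groups (O-alkyl on the upper unit, S-aryl on the middle unit) let the dimer arrive already armed at C4.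
5. Ring order: none of the nine rings of the target is built; rings A, B and C of each unit come from (+)-catechin (used twice) and (+)-gallocatechin. The only ring formed is the temporary 14-membered dilactone of the key step, opened again one step later.

Key step: step 10

Remark on the chemistry (assumption): α/β follow the usual flavan convention (2-aryl α and O3 β in all three units, so 4α = 3,4-trans and 4β = 3,4-cis). The C4 configuration of every C4-oxygenated or C4-thio electrophile precursor is drawn as 4β (entry anti to the 2-aryl group); it is immaterial, because that centre is planarised on ionisation.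

**Route**

Step 1
Reactants: 1 (+)-catechin
Product: 2 5,7,3',4'-tetra-O-benzyl-(+)-catechin
Conditions: BnBr (4.2 equiv), K2CO3, DMF, 0 °C → rt, N2
Reagents that add atoms: benzyl bromide, BrCc1ccccc1
Why: Williamson ether synthesis in which carbonate deprotonates only the four phenols, so the aliphatic 3-OH stays free and no stereocentre is touched.

Step 2
Reactants: 2 5,7,3',4'-tetra-O-benzyl-(+)-catechin
Product: 3 5,7,3',4'-tetra-O-benzyl-4β-(2-ethoxyethoxy)catechin
Conditions: DDQ (2 equiv), HOCH2CH2OEt (5 equiv), CH2Cl2, rt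
Reagents that add atoms: 2-ethoxyethanol, CCOCCO
Why: DDQ benzylic C–H oxidation (hydride abstraction from C4 gives the ring A-stabilised cation), trapped by the alcohol anti to the 2-aryl group to give a C4 centre that serves only as leaving-group carrier.

Step 3
Reactants: 3 5,7,3',4'-tetra-O-benzyl-4β-(2-ethoxyethoxy)catechin
Product: 4 3-O-acetyl-5,7,3',4'-tetra-O-benzyl-4β-(2-ethoxyethoxy)catechin
Conditions: Ac2O, pyridine, DMAP (cat.), CH2Cl2, rt
Reagents that add atoms: acetic anhydride, CC(=O)OC(C)=O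
Why: DMAP-catalysed acetylation of the secondary alcohol installs the participating group for the first interflavan bond without changing any stereocentre.

Step 4
Reactants: 5 (+)-gallocatechin
Product: 6 5,7,3',4',5'-penta-O-benzyl-(+)-gallocatechin
Conditions: BnBr (5.3 equiv), K2CO3, degassed DMF, 0 °C → rt, N2
Reagents that add atoms: benzyl bromide, BrCc1ccccc1
Why: Williamson ether synthesis of the five phenols under carbonate, with exclusion of air to protect the pyrogallol ring, leaving the 3-OH and both stereocentres untouched.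

Step 5
Reactants: 6 5,7,3',4',5'-penta-O-benzyl-(+)-gallocatechin
Product: 7 5,7,3',4',5'-penta-O-benzyl-4β-(2-ethoxyethoxy)gallocatechin
Conditions: DDQ (2 equiv), HOCH2CH2OEt (5 equiv), CH2Cl2, rt
Reagents that add atoms: 2-ethoxyethanol, CCOCCO
Why: DDQ benzylic C–H oxidation at C4 with alcohol trapping, as in step 2, the C4 centre again being only a leaving-group carrier.

Step 6
Reactants: 7 5,7,3',4',5'-penta-O-benzyl-4β-(2-ethoxyethoxy)gallocatechin
Product: 8 5,7,3',4',5'-penta-O-benzyl-4β-(2,6-dimethylphenylthio)gallocatechin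
Conditions: 2,6-Me2C6H3SH (4 equiv), BF3·OEt2 (0.2 equiv), CH2Cl2, −78 → −40 °C
Reagents that add atoms: 2,6-dimethylbenzenethiol, Cc1cccc(C)c1S
Why: Lewis-acid-mediated O,S-exchange (thiolysis) through the C4 cation, in which the soft thiol in excess outcompetes ring A of a second molecule and gives a thioether that hard Lewis acids do not ionise.

Step 7
Reactants: 4 3-O-acetyl-5,7,3',4'-tetra-O-benzyl-4β-(2-ethoxyethoxy)catechin; 8 5,7,3',4',5'-penta-O-benzyl-4β-(2,6-dimethylphenylthio)gallocatechin
Product: 9 3-O-acetyl-5,7,3',4'-tetra-O-benzylcatechin-(4α→8)-[5,7,3',4',5'-penta-O-benzyl-4β-(2,6-dimethylphenylthio)gallocatechin]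
Conditions: 8 (2 equiv, excess recovered), TMSOTf (0.3 equiv), 4 Å MS, CH2Cl2, −78 °C; Et3N quench
Reagents that add atoms: none
Why: Intermolecular Friedel–Crafts flavan coupling in which TMSOTf ionises only the C4–O bond of 4, the 3-acetoxy group bridges the β face as a dioxolenium ion so that C8 of 8 (the least hindered nucleophilic position of its ring A) attacks from the α face and sets the 3,4-trans (4α) centre, while the hindered arylthio group should neither ionise nor transfer.

Step 8
Reactants: 2 5,7,3',4'-tetra-O-benzyl-(+)-catechin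
Product: 10 5,7,3',4'-tetra-O-benzylcatechin 3-O-(hydrogen glutarate)
Conditions: glutaric anhydride (3 equiv), DMAP, Et3N, CH2Cl2, rt; dilute HCl work-up
Reagents that add atoms: glutaric anhydride, O=C1CCCC(=O)O1
Why: DMAP-catalysed ring-opening of the cyclic anhydride by the secondary alcohol gives the half ester with retention at C3.

Step 9
Reactants: 9 dimer thioether (free 3-OH on the gallocatechin unit); 10 5,7,3',4'-tetra-O-benzylcatechin 3-O-(hydrogen glutarate)
Product: 11 strapped seco-trimer: glutarate diester joining O3 of the gallocatechin unit of 9 to O3 of tetra-O-benzylcatechin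
Conditions: DCC (1.5 equiv), DMAP (0.3 equiv), CH2Cl2, 0 °C → rt
Reagents that add atoms: none
Why: Steglich esterification of the only free hydroxyl of 9 with acid 10, which affects no stereocentre.

Step 10
Reactants: 11 strapped seco-trimer
Product: 12 macrocyclic trimer: 3-O-acetyl-tetra-O-benzylcatechin-(4α→8)-penta-O-benzylgallocatechin-(4β→8)-tetra-O-benzylcatechin with an O3(middle),O3(bottom) glutarate bridge
Conditions: NIS (1.3 equiv), 4 Å MS, CH2Cl2 (0.001 M), −78 → −30 °C; aq. Na2S2O3
Reagents that add atoms: none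
Why: NIS iodinates the sulfur of the 2,6-dimethylphenylthio group, which leaves as the sulfenyl iodide and gives the C4 benzylic cation of the middle unit, stabilised as a quinone-methide oxocarbenium by O1, O5 and O7 of its ring A; C8 of ring A of the strapped catechin then attacks C4 and loses H8 (intramolecular Friedel–Crafts alkylation). The closest known reaction types are the Lewis-acid-mediated intramolecular condensation of diester-linked flavan-3-ol units and the thiophile activation of 4-arylthioflavans. One temporary 14-membered dilactone ring is closed by C-alkylation under high dilution (macrocyclisation with both reacting atoms endocyclic). The new C4 stereocentre is controlled by the strap: anchored on the β-oriented O3 next to C4, it should deliver the arene to the β face, which is also the axial trajectory on the half-chair cation with 2-aryl and 3-acyloxy equatorial, so the 3,4-cis (4β) bond is expected where untethered coupling favours 4α. The step needs C8 over C6 regioselectivity (C6 lies between two benzyloxy groups and is intrinsically less reactive), sulfur activation ahead of arene iodination (soft thiophile, low temperature) and intra- over intermolecular attack (dilution).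

Step 11
Reactants: 12 macrocyclic trimer
Product: 13 trideca-O-benzyl catechin-(4α→8)-gallocatechin-(4β→8)-catechin (three free 3-OH groups)
Conditions: NaOMe (0.5 equiv), MeOH–THF (1:1), rt → 40 °C; AcOH quench
Reagents that add atoms: none
Why: Zemplén-type transesterification in which methoxide cleaves both glutarate ester bonds and the acetate at the acyl carbons, so every C–O stereocentre is retained.

Step 12
Reactants: 13 trideca-O-benzyl trimer
Product: 14 catechin-(4α→8)-gallocatechin-(4β→8)-catechin (target)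
Conditions: H2 (1 atm), Pd(OH)2/C, THF–MeOH–H2O (20:1:1), rt; filtration and lyophilisation under Ar
Reagents that add atoms: none
Why: Catalytic hydrogenolysis of the thirteen aryl benzyl ethers under neutral conditions, which leaves the interflavan C–C bonds and all eight stereocentres untouched.

**Compound list**

1 | (+)-catechin, (2R,3S)-2-(3,4-dihydroxyphenyl)chromane-3,5,7-triol | Oc1cc(O)c2c(c1)O[C@H](c1ccc(O)c(O)c1)[C@@H](O)C2 | starting material
2 | 5,7,3',4'-tetra-O-benzyl-(+)-catechin (2R,3S) | O(Cc9ccccc9)c1cc(OCc9ccccc9)c2c(c1)O[C@H](c1ccc(OCc9ccccc9)c(OCc9ccccc9)c1)[C@@H](O)C2 | intermediate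
3 | 5,7,3',4'-tetra-O-benzyl-4β-(2-ethoxyethoxy)catechin (2,4-trans, 3-OH free) | O(Cc9ccccc9)c1cc(OCc9ccccc9)c2c(c1)O[C@H](c1ccc(OCc9ccccc9)c(OCc9ccccc9)c1)[C@@H](O)[C@H]2OCCOCC | intermediate
4 | 3-O-acetyl-5,7,3',4'-tetra-O-benzyl-4β-(2-ethoxyethoxy)catechin | O(Cc9ccccc9)c1cc(OCc9ccccc9)c2c(c1)O[C@H](c1ccc(OCc9ccccc9)c(OCc9ccccc9)c1)[C@@H](OC(C)=O)[C@H]2OCCOCC | intermediate
5 | (+)-gallocatechin, (2R,3S)-2-(3,4,5-trihydroxyphenyl)chromane-3,5,7-triol | Oc1cc(O)c2c(c1)O[C@H](c1cc(O)c(O)c(O)c1)[C@@H](O)C2 | starting material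
6 | 5,7,3',4',5'-penta-O-benzyl-(+)-gallocatechin (2R,3S) | O(Cc9ccccc9)c1cc(OCc9ccccc9)c2c(c1)O[C@H](c1cc(OCc9ccccc9)c(OCc9ccccc9)c(OCc9ccccc9)c1)[C@@H](O)C2 | intermediate
7 | 5,7,3',4',5'-penta-O-benzyl-4β-(2-ethoxyethoxy)gallocatechin | O(Cc9ccccc9)c1cc(OCc9ccccc9)c2c(c1)O[C@H](c1cc(OCc9ccccc9)c(OCc9ccccc9)c(OCc9ccccc9)c1)[C@@H](O)[C@H]2OCCOCC | intermediate
8 | 5,7,3',4',5'-penta-O-benzyl-4β-(2,6-dimethylphenylthio)gallocatechin | O(Cc9ccccc9)c1cc(OCc9ccccc9)c2c(c1)O[C@H](c1cc(OCc9ccccc9)c(OCc9ccccc9)c(OCc9ccccc9)c1)[C@@H](O)[C@H]2Sc1c(C)cccc1C | intermediate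
9 | 3-O-acetyl-5,7,3',4'-tetra-O-benzylcatechin-(4α→8)-[5,7,3',4',5'-penta-O-benzyl-4β-(2,6-dimethylphenylthio)gallocatechin] | O(Cc9ccccc9)c1cc(OCc9ccccc9)c2c(c1)O[C@H](c1ccc(OCc9ccccc9)c(OCc9ccccc9)c1)[C@@H](OC(C)=O)[C@@H]2c1c(OCc9ccccc9)cc(OCc9ccccc9)c2c1O[C@H](c1cc(OCc9ccccc9)c(OCc9ccccc9)c(OCc9ccccc9)c1)[C@@H](O)[C@H]2Sc1c(C)cccc1C | intermediate
10 | 5,7,3',4'-tetra-O-benzylcatechin 3-O-(hydrogen glutarate) | O(Cc9ccccc9)c1cc(OCc9ccccc9)c2c(c1)O[C@H](c1ccc(OCc9ccccc9)c(OCc9ccccc9)c1)[C@@H](OC(=O)CCCC(O)=O)C2 | intermediate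
11 | strapped seco-trimer: dimer 9 esterified at O3 of its gallocatechin unit with the glutarate of 10 | O(Cc9ccccc9)c1cc(OCc9ccccc9)c2c(c1)O[C@H](c1ccc(OCc9ccccc9)c(OCc9ccccc9)c1)[C@@H](OC(C)=O)[C@@H]2c1c(OCc9ccccc9)cc(OCc9ccccc9)c2c1O[C@H](c1cc(OCc9ccccc9)c(OCc9ccccc9)c(OCc9ccccc9)c1)[C@@H](OC(=O)CCCC(=O)O[C@H]3Cc4c(OCc9ccccc9)cc(OCc9ccccc9)cc4O[C@@H]3c3ccc(OCc9ccccc9)c(OCc9ccccc9)c3)[C@H]2Sc1c(C)cccc1C | intermediate
12 | macrocyclic trimer: 3-O-acetyl-tetra-O-benzylcatechin-(4α→8)-penta-O-benzylgallocatechin-(4β→8)-tetra-O-benzylcatechin, O3(middle),O3(bottom)-glutarate (14-membered dilactone) | O(Cc9ccccc9)c1cc(OCc9ccccc9)c2c(c1)O[C@H](c1ccc(OCc9ccccc9)c(OCc9ccccc9)c1)[C@@H](OC(C)=O)[C@@H]2c1c(OCc9ccccc9)cc(OCc9ccccc9)c2c1O[C@H](c1cc(OCc9ccccc9)c(OCc9ccccc9)c(OCc9ccccc9)c1)[C@@H](OC(=O)CCCC(=O)O[C@H]3Cc4c(OCc9ccccc9)cc(OCc9ccccc9)c5c4O[C@@H]3c3ccc(OCc9ccccc9)c(OCc9ccccc9)c3)[C@H]25 | intermediate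
13 | trideca-O-benzyl catechin-(4α→8)-gallocatechin-(4β→8)-catechin (three free 3-OH) | O(Cc9ccccc9)c1cc(OCc9ccccc9)c2c(c1)O[C@H](c1ccc(OCc9ccccc9)c(OCc9ccccc9)c1)[C@@H](O)[C@@H]2c1c(OCc9ccccc9)cc(OCc9ccccc9)c2c1O[C@H](c1cc(OCc9ccccc9)c(OCc9ccccc9)c(OCc9ccccc9)c1)[C@@H](O)[C@H]2c1c(OCc9ccccc9)cc(OCc9ccccc9)c2c1O[C@H](c1ccc(OCc9ccccc9)c(OCc9ccccc9)c1)[C@@H](O)C2 | intermediate
14 | catechin-(4α→8)-gallocatechin-(4β→8)-catechin (CNP0302529.2) | Oc1cc(O)c2c(c1)O[C@H](c1ccc(O)c(O)c1)[C@@H](O)[C@@H]2c1c(O)cc(O)c2c1O[C@H](c1cc(O)c(O)c(O)c1)[C@@H](O)[C@H]2c1c(O)cc(O)c2c1O[C@H](c1ccc(O)c(O)c1)[C@@H](O)C2 | target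

**Totals**

Total step count: 12.
Longest linear sequence: 8 steps (steps 4, 5, 6, 7, 9, 10, 11, 12 from (+)-gallocatechin; equally steps 1, 2, 3, 7, 9, 10, 11, 12 from (+)-catechin).

**Steps most likely to fail**

Step 10 (key step). What may go wrong: the strap may not steer the arene to the β face, so that the 3,4-trans bond forms; attack may occur through C6; intermolecular alkylation may compete with macrocyclisation; NIS may iodinate ring A.

Step 7. What may go wrong: loss of orthogonality, either by ionisation of the C4–S bond of 8 or by transfer of its arylthio group to the cation from 4, together with self-condensation of 4. The fallback keeps the nucleophile free of any C4 group and arms the dimer afterwards; it sets out from 4 and 6 and comes back at 9. TMSOTf-catalysed coupling of 4 with excess 6 (CH2Cl2, −78 °C) should give the plain dimer F1. DDQ with 2-ethoxyethanol then oxidises the only benzylic CH2 group, C4 of the gallocatechin unit, to the 4-(2-ethoxyethoxy) dimer F2. Exchange with 2,6-dimethylbenzenethiol (BF3·OEt2, CH2Cl2, −78 °C) gives 9.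

Step 9. What may go wrong: slow acylation of the hindered O3 of 9 (flanked by the 2-aryl and 4-arylthio groups) and rearrangement of the activated acid to the N-acylurea. The fallback builds the strap in the opposite order; it sets out from 9 and comes back at 11. The hindered alcohol of 9 is opened onto the small, reactive glutaric anhydride (DMAP, Et3N, CH2Cl2, 40 °C) to give the dimer hydrogen glutarate F3. Its acid is then esterified with the unhindered 3-OH of 2 (2,4,6-trichlorobenzoyl chloride, Et3N, then DMAP, toluene; Yamaguchi esterification) to give 11.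

**Further compounds**

F1 | step 7 | 3-O-acetyl-5,7,3',4'-tetra-O-benzylcatechin-(4α→8)-5,7,3',4',5'-penta-O-benzylgallocatechin | O(Cc9ccccc9)c1cc(OCc9ccccc9)c2c(c1)O[C@H](c1ccc(OCc9ccccc9)c(OCc9ccccc9)c1)[C@@H](OC(C)=O)[C@@H]2c1c(OCc9ccccc9)cc(OCc9ccccc9)c2c1O[C@H](c1cc(OCc9ccccc9)c(OCc9ccccc9)c(OCc9ccccc9)c1)[C@@H](O)C2
F2 | step 7 | F1 with 4β-(2-ethoxyethoxy) on the gallocatechin unit | O(Cc9ccccc9)c1cc(OCc9ccccc9)c2c(c1)O[C@H](c1ccc(OCc9ccccc9)c(OCc9ccccc9)c1)[C@@H](OC(C)=O)[C@@H]2c1c(OCc9ccccc9)cc(OCc9ccccc9)c2c1O[C@H](c1cc(OCc9ccccc9)c(OCc9ccccc9)c(OCc9ccccc9)c1)[C@@H](O)[C@H]2OCCOCC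
F3 | step 9 | dimer 9 as its 3-O-(hydrogen glutarate) on the gallocatechin unit | O(Cc9ccccc9)c1cc(OCc9ccccc9)c2c(c1)O[C@H](c1ccc(OCc9ccccc9)c(OCc9ccccc9)c1)[C@@H](OC(C)=O)[C@@H]2c1c(OCc9ccccc9)cc(OCc9ccccc9)c2c1O[C@H](c1cc(OCc9ccccc9)c(OCc9ccccc9)c(OCc9ccccc9)c1)[C@@H](OC(=O)CCCC(O)=O)[C@H]2Sc1c(C)cccc1C
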